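**Design of a synthesis of 5-hydroxy-7-methoxy-6-(3-methylbut-2-enyl)-3-(2,4,5-trimethoxyphenyl)chromen-4-one (16)**

## The problem

Target 16 is an isoflavone: a benzopyranone (rings A and C fused at C4a–C8a) carrying the 2,4,5-trimethoxyphenyl ring B at C3. It has no stereocentre, so there is no stereocontrol to plan, and the task is one of connectivity and regiochemistry. Ring A is a fully differentiated phloroglucinol: one oxygen is O1 of ring C, one is the free chelated 5-OH, one is the 7-OMe, and the prenyl group sits at C6 between the last two. C8 is electronically almost the same as C6, so the prenyl position must be enforced by the structure, not hoped for. The sensitive groups are: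

- the prenyl alkene next to a free phenol, which acid cyclises to a dihydropyran and which halogens and oxidants attack;
- C2 of the pyranone, which hydroxide or alkoxide attacks with ring opening;
- the very electron-rich ring B, which is easily halogenated or oxidised.

The feature that makes the key step possible is that the C4 carbonyl lies between aryl carbon C4a and the aryl-bearing C3, while O1–C2 is an enol ether bond. Ring C can therefore be taken apart into an iodophenol, carbon monoxide and a 1-aryl-2-methoxyvinyl unit. Without the prenyl group, ring A has a mirror plane through C4a and C7, so O1 and the 5-oxygen are equivalent and the iodophenol can be the symmetric 2-iodo-5-methoxyresorcinol 2. The hydroxyl left over at C5 then has only one ortho carbon that carries hydrogen, C6, which settles where a sigmatropic shift delivers carbon.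

## Retrosynthesis

**16 to 15.** The trisubstituted C=C bond of the prenyl group is cut, leading back to the 6-allyl compound 15 and 2-methylbut-2-ene. Direct C-prenylation of a 5-hydroxy-7-methoxyisoflavone would give C6, C8 and O-alkylated products. Carrying a prenyl group through the earlier palladium, bromine and acid steps would expose its alkene. Cross-metathesis only asks for a catalyst that tolerates a chelated phenol and leaves the C2=C3 enol ether alone.

**15 to 14 to 13.** The C6–CH2 bond is cut by an aromatic Claisen disconnection to the 5-O-allyl ether 14, and the O–allyl bond is then cut to give phenol 13. The 5-oxygen has C4a and C6 as ortho carbons, and only C6 bears hydrogen, so the [3,3] shift has one outcome. A 2-methylbut-3-en-2-yl ether would give the prenyl group directly and save one step. It would, however, require a tertiary ether at the hindered, hydrogen-bonded peri hydroxyl, which is the weaker alkylation; the primary allyl ether followed by metathesis is preferred. Compound 13 has one hydroxyl and no carbon substituent on ring A, so it is much simpler than 16.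

**13 to 2 + 11 + 10 (key disconnection).** Three bonds are cut: C4a–C4, C4–C3 and O1–C2. This yields the symmetric iodoresorcinol 2, carbon monoxide 11 and the vinylboronate 10. The neighbouring cuts remove less: a C3–C1' Suzuki cut needs a preformed 3-halochromone, and a deoxybenzoin cut needs a regioselective acylation of an unsymmetrical phenol. The chosen cut removes ring C entirely and leaves two trivial pieces plus one three-step fragment, and symmetry removes the question of which oxygen closes. The forward reaction must insert CO before transmetalation and must then close the ring by displacing methoxide.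

**2 to 1.** The C–I bond is cut, leading to commercial 5-methoxyresorcinol 1. The forward step is an iodination that must go to the carbon between the two hydroxyls.

**10 to 8 + 9, 8 to 6, 6 to 3 + 4.** The C–B bond is cut to give the alkenyl bromide 8 and bis(pinacolato)diboron 9. The C–Br bond is cut to give the enol ether 6. The enol ether C=C bond is cut to give 2,4,5-trimethoxybenzaldehyde 3 and the methoxymethyl phosphonium salt 4. Ring B is bought with all three methoxy groups in place. The double-bond geometry never needs control, because it is lost when methanol leaves in the key step.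

## Roads not taken

**Alternative 1: carbene-catalysed crossed benzoin closing ring C.** The cut is C3–C4. The keto-aldehyde A1, a salicylaldehyde carrying a phenacyl ether, would be treated with a triazolium-derived carbene. The Breslow intermediate of the aldehyde would add to the tethered aryl ketone and give the racemic 3-hydroxychromanone A2. Dehydration across C2–C3 and removal of the methoxymethyl group would then reach 13.
- Merits: the key step is catalytic and metal-free, and intramolecular aldehyde–ketone benzoin closure to 3-hydroxychromanones is an established reaction class. In this respect it stands on firmer precedent than the three-component annulation chosen here.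
- Weak points: A1 needs a salicylaldehyde whose three oxygens are all different, so several protecting-group steps come before the key step. The aldehyde is hindered and electron-rich, which slows Breslow formation. Base can divert the phenacyl ether into Rap–Stoermer condensation to a 2-aroylbenzofuran. A stereocentre is made only to be destroyed, and the tertiary α-keto alcohol must then be dehydrated.
- Comparison: it ends at 13 and needs the same prenylation endgame, but takes roughly four more steps to get there. The chosen plan sets a one-step iodide, a three-step boronate and no redox or protecting-group corrections against its better-precedented key step.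

**Alternative 2: Claisen–Dieckmann annulation building ring A.** The cuts are C7–C8 and C5–C6. The lateral carbanion of the methylpyranone ester A3 would be acylated by the ester A4. The new ketone enolate would then close onto the pyranone ester to give the 5,7-dihydroxy-6-prenylisoflavone A5. Selective methylation of the non-chelated 7-OH would finish 16.
- Merits: the prenyl group is placed at C6 by construction, with no Claisen rearrangement and no metathesis. After its key step only one easy step remains, against three in the chosen plan. On endgame economy and on certainty of the prenyl position this road is better.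
- Weak points: A3 already carries ring B and has no short preparation. Its unsubstituted pyranone carbon (C2 of the chromone) is open to attack by the strong base needed in excess. A4 is an enolisable ester that can self-condense instead of acylating the lateral anion. Two carbon–carbon bonds must form in sequence under conditions in which the 4-pyranone is fragile.
- Comparison: the chosen plan pays three well-precedented endgame steps for fragments that are each one to three steps from catalogue compounds, and for a key step run under weakly basic conditions.

**Alternative 3: Dötz benzannulation building ring B.** The cuts are C5'–C6', C1'–C2' and C2'–C3'. The chromium carbene A6 would react with the ethynylchromone A7 and one CO ligand to give the 2'-phenol A8. O-Methylation and removal of the 5-O-methyl group would then reach 13.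
- Merits: benzannulation with terminal alkynes is regiochemically reliable, and it would deliver a differentiated 2'-oxygen, which is useful for 2'-hydroxy congeners.
- Weak points: ring B is the one ring that can be bought with the right substitution, so the step builds what is available. Chromium is stoichiometric. A7 is an electron-poor, Michael-accepting alkyne of the kind that lowers benzannulation efficiency. Two oxygen-adjustment steps follow, and the C6 prenyl problem is untouched.
- Comparison: it offers no advantage for this target. The chosen plan is shorter and forms the ring that actually needs forming.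

Key step: step 5

## Route

Assumption: 6, 8, 10 and 12 are handled as mixtures of double-bond isomers and 7 as a mixture of diastereomers, because this geometry is erased when methanol is lost in step 5; their SMILES therefore carry no stereodescriptors.

Step 1
Reactants: 1 5-methoxybenzene-1,3-diol (5-methoxyresorcinol)
Product: 2 2-iodo-5-methoxybenzene-1,3-diol
Conditions: I2 (1.05 equiv), NaHCO3, H2O/THF, 0 °C to rt
Reagents that add atoms: iodine, II
Why: Electrophilic aromatic iodination of the phenoxide; under I2/NaHCO3 in water resorcinols are iodinated preferentially at the carbon between the two hydroxyls, and 2 should be separable from any 4-iodo isomer and diiodide by crystallisation or chromatography.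

Step 2
Reactants: 3 2,4,5-trimethoxybenzaldehyde; 4 (methoxymethyl)triphenylphosphonium chloride
Product: 6 1,2,4-trimethoxy-5-(2-methoxyethenyl)benzene (E/Z mixture), via ylide Ph3P=CHOMe 5 (not isolated)
Conditions: KOtBu, THF, 0 °C to rt
Reagents that add atoms: none
Why: Wittig olefination with the methoxymethylene ylide generated in the flask; the mixture of enol ether isomers is acceptable because the geometry is not carried into the target.

Step 3
Reactants: 6 1,2,4-trimethoxy-5-(2-methoxyethenyl)benzene
Product: 8 1-(1-bromo-2-methoxyethenyl)-2,4,5-trimethoxybenzene (mixture of double-bond isomers), via dibromide 7 (not isolated)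
Conditions: Br2 (1.0 equiv), CH2Cl2, −78 °C; then DBU, −78 °C to rt
Reagents that add atoms: bromine, BrBr
Why: Bromination–dehydrobromination of an enol ether: at −78 °C bromine adds to the enol ether faster than it substitutes the arene, and base then removes the bromide on the acetal carbon together with the benzylic proton, leaving bromine on the aryl-bearing carbon, as in the conversion of dihydropyran to 5-bromo-3,4-dihydro-2H-pyran.

Step 4
Reactants: 8 1-(1-bromo-2-methoxyethenyl)-2,4,5-trimethoxybenzene; 9 bis(pinacolato)diboron
Product: 10 2-[2-methoxy-1-(2,4,5-trimethoxyphenyl)ethenyl]-4,4,5,5-tetramethyl-1,3,2-dioxaborolane (mixture of double-bond isomers)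
Conditions: PdCl2(PPh3)2 (3 mol %), PPh3 (6 mol %), KOPh, toluene, 50 °C
Reagents that add atoms: none
Why: Miyaura borylation of a 1-alkenyl bromide; the weak phenoxide base activates the diboron without promoting Suzuki coupling of the product with unreacted bromide, and the enol ether boronate is purified under non-acidic conditions.

Step 5
Reactants: 2 2-iodo-5-methoxybenzene-1,3-diol; 11 carbon monoxide; 10 2-[2-methoxy-1-(2,4,5-trimethoxyphenyl)ethenyl]-4,4,5,5-tetramethyl-1,3,2-dioxaborolane
Product: 13 5-hydroxy-7-methoxy-3-(2,4,5-trimethoxyphenyl)chromen-4-one, via methoxyvinyl ketone 12 (not isolated)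
Conditions: PdCl2(PPh3)2 (5 mol %), K2CO3 (3 equiv), CO (1 atm), 10 (1.5 equiv), anisole, 80 °C; then 1 M HCl on work-up
Reagents that add atoms: none
Why: Proposed new method: zerovalent palladium formed from PdCl2(PPh3)2 adds oxidatively to the C–I bond of 2, CO inserts to give the 2,6-dioxygenated aroylpalladium species, and transmetalation with the carbonate- or phenoxide-activated boronate 10 followed by reductive elimination gives ketone 12 (bonds C4a–C4 and C4–C3). A flanking phenoxide of 12 then adds to the methoxy-bearing β-carbon and expels methoxide, a 6-endo-trig oxa-Michael addition–elimination that forms O1–C2 and closes ring C as the pyranone. The closest known reactions are the carbonylative Suzuki–Miyaura ketone synthesis from di-ortho-substituted aryl iodides and the carbonylative annulation of 2-iodophenols with terminal alkynes to chromones; ring closure of 2-hydroxyaryl β-alkoxyvinyl or β-aminovinyl ketones to chromones is routine. No stereocentre is formed, and the geometry of 10 is lost in the addition–elimination. The step needs carbonylative coupling to outrun direct coupling, which the two ortho oxygens secure by slowing transmetalation at the hindered arylpalladium while the electron-rich aryl group migrates readily to CO. The ring closure poses no regiochemical choice, because the mirror symmetry of 2 makes the two hydroxyls equivalent: whichever closes becomes O1 and the other remains as the chelated 5-OH.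

Step 6
Reactants: 13 5-hydroxy-7-methoxy-3-(2,4,5-trimethoxyphenyl)chromen-4-one
Product: 14 7-methoxy-5-(prop-2-enyloxy)-3-(2,4,5-trimethoxyphenyl)chromen-4-one
Conditions: allyl bromide (1.5 equiv), K2CO3, DMF, 60 °C
Reagents that add atoms: allyl bromide, C=CCBr
Why: Williamson etherification of the only hydroxyl; chelation to the C4 carbonyl slows the reaction but warm carbonate in DMF should suffice, and dry carbonate spares C2 of the pyranone.

Step 7
Reactants: 14 7-methoxy-5-(prop-2-enyloxy)-3-(2,4,5-trimethoxyphenyl)chromen-4-one
Product: 15 5-hydroxy-7-methoxy-6-(prop-2-enyl)-3-(2,4,5-trimethoxyphenyl)chromen-4-one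
Conditions: Eu(fod)3 (10 mol %), PhCl, 110 °C
Reagents that add atoms: none
Why: Aromatic Claisen rearrangement accelerated by Eu(fod)3 chelated between the C4 carbonyl and the ether oxygen; C6 is the only ortho carbon bearing hydrogen, so the allyl group arrives there and the dienone tautomerises to the chelated phenol.

Step 8
Reactants: 15 5-hydroxy-7-methoxy-6-(prop-2-enyl)-3-(2,4,5-trimethoxyphenyl)chromen-4-one
Product: 16 5-hydroxy-7-methoxy-6-(3-methylbut-2-enyl)-3-(2,4,5-trimethoxyphenyl)chromen-4-one
Conditions: 2-methylbut-2-ene (excess), second-generation Grubbs catalyst (5 mol %), CH2Cl2, 35 °C, sealed vessel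
Reagents that add atoms: 2-methylbut-2-ene, CC=C(C)C
Why: Olefin cross-metathesis with excess 2-methylbut-2-ene turns the terminal allyl group into the prenyl group with release of propene; the trisubstituted product alkene and the C2=C3 enol ether of the pyranone are not substrates for the catalyst, and the chelated phenol is tolerated.

## Compound list

1 | 5-methoxybenzene-1,3-diol (5-methoxyresorcinol) | COc1cc(O)cc(O)c1 | starting material
2 | 2-iodo-5-methoxybenzene-1,3-diol | COc1cc(O)c(I)c(O)c1 | intermediate
3 | 2,4,5-trimethoxybenzaldehyde | COc1cc(OC)c(C=O)cc1OC | starting material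
4 | (methoxymethyl)triphenylphosphonium chloride | COC[P+](c1ccccc1)(c1ccccc1)c1ccccc1.[Cl-] | starting material
5 | methoxymethylidene(triphenyl)phosphorane (ylide, formed in the flask, not isolated) | COC=P(c1ccccc1)(c1ccccc1)c1ccccc1 | intermediate
6 | 1,2,4-trimethoxy-5-(2-methoxyethenyl)benzene (E/Z mixture) | COC=Cc1cc(OC)c(OC)cc1OC | intermediate
7 | 1-(1,2-dibromo-2-methoxyethyl)-2,4,5-trimethoxybenzene (mixture of diastereomers, not isolated) | COC(Br)C(Br)c1cc(OC)c(OC)cc1OC | intermediate
8 | 1-(1-bromo-2-methoxyethenyl)-2,4,5-trimethoxybenzene (mixture of double-bond isomers) | COC=C(Br)c1cc(OC)c(OC)cc1OC | intermediate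
9 | bis(pinacolato)diboron | CC1(C)OB(B2OC(C)(C)C(C)(C)O2)OC1(C)C | starting material
10 | 2-[2-methoxy-1-(2,4,5-trimethoxyphenyl)ethenyl]-4,4,5,5-tetramethyl-1,3,2-dioxaborolane (mixture of double-bond isomers) | COC=C(B1OC(C)(C)C(C)(C)O1)c1cc(OC)c(OC)cc1OC | intermediate
11 | carbon monoxide | [C-]#[O+] | starting material
12 | 1-(2,6-dihydroxy-4-methoxyphenyl)-3-methoxy-2-(2,4,5-trimethoxyphenyl)prop-2-en-1-one (mixture of double-bond isomers, not isolated) | COC=C(C(=O)c1c(O)cc(OC)cc1O)c1cc(OC)c(OC)cc1OC | intermediate
13 | 5-hydroxy-7-methoxy-3-(2,4,5-trimethoxyphenyl)chromen-4-one | COc1cc(O)c2c(c1)occ(-c1cc(OC)c(OC)cc1OC)c2=O | intermediate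
14 | 7-methoxy-5-(prop-2-enyloxy)-3-(2,4,5-trimethoxyphenyl)chromen-4-one | C=CCOc1cc(OC)cc2occ(-c3cc(OC)c(OC)cc3OC)c(=O)c12 | intermediate
15 | 5-hydroxy-7-methoxy-6-(prop-2-enyl)-3-(2,4,5-trimethoxyphenyl)chromen-4-one | COc1cc2occ(-c3cc(OC)c(OC)cc3OC)c(=O)c2c(O)c1CC=C | intermediate
16 | 5-hydroxy-7-methoxy-6-(3-methylbut-2-enyl)-3-(2,4,5-trimethoxyphenyl)chromen-4-one | COc1cc(OC)c(-c2coc3cc(OC)c(CC=C(C)C)c(O)c3c2=O)cc1OC | target

## Step count and risks

Total step count: 8. Longest linear sequence: 7 steps (3 to 6 to 8 to 10 to 13 to 14 to 15 to 16); the iodide 2 is made in one step on a separate branch.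

**Step 5 (key step, proposed new method).** Several processes may compete with the desired sequence:
- capture of the aroylpalladium intermediate by phenoxide or adventitious water, giving ester or acid formation instead of transmetalation;
- direct coupling without CO insertion, which after loss of methanol would lead to benzofuran formation;
- protodeboronation of the enol ether boronate under the basic conditions;
- reductive loss of iodine from the very electron-rich iodide.

Fallback by known chemistry, setting out from aldehyde 3 and returning at 13: Claisen–Schmidt condensation of 3 with commercial 1-(2-hydroxy-4,6-dimethoxyphenyl)ethanone (KOH, EtOH) should give (E)-1-(2-hydroxy-4,6-dimethoxyphenyl)-3-(2,4,5-trimethoxyphenyl)prop-2-en-1-one F1. Oxidative 1,2-aryl migration with Tl(NO3)3·3H2O in MeOH/HC(OMe)3, favoured by the electron-rich migrating ring, should give 1-(2-hydroxy-4,6-dimethoxyphenyl)-3,3-dimethoxy-2-(2,4,5-trimethoxyphenyl)propan-1-one F2. Acid (HCl, MeOH, reflux) should close this to 5,7-dimethoxy-3-(2,4,5-trimethoxyphenyl)chromen-4-one F3. BCl3 (CH2Cl2, 0 °C) should then remove only the methyl group peri to the carbonyl, through the six-membered boron chelate, and give 13.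

**Step 3.** Ring bromination of the trimethoxyarene may compete with addition to the enol ether. The doubly activated benzylic bromide of 7 may ionise before elimination, or elimination may take the other direction. Fallback, from 6 and returning at 8: methoxybromination with NBS in MeOH (0 °C), a milder bromonium source that never forms an α-bromo ether, should give 1-(1-bromo-2,2-dimethoxyethyl)-2,4,5-trimethoxybenzene F4. Elimination of methanol from this acetal with TMSOTf/iPr2NEt (CH2Cl2, −20 °C to rt) should give 8.

**Step 1.** Iodination may also occur at C4, between hydroxyl and methoxyl, or twice, because all three ring positions are activated. Fallback, from 1 and returning at 2: protection with MOMCl/iPr2NEt should give 1-methoxy-3,5-bis(methoxymethoxy)benzene F5. Directed ortho-lithiation between the two acetal oxygens (n-BuLi, THF, 0 °C) and quenching with I2 should give 2-iodo-5-methoxy-1,3-bis(methoxymethoxy)benzene F6. Mild acid (HCl, MeOH, rt) should release 2; here the iodine position is fixed by the metalation.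

**Step 7.** Cleavage of the peri allyl ether back to the phenol may outpace the [3,3] shift, or the rearrangement may be sluggish at temperatures the substrate tolerates. Fallback, from 13 and returning at 16: alkylation with 3-chloro-3-methylbut-1-yne (CuCl2·2H2O cat., DBU, MeCN, 0 °C) should give 7-methoxy-5-(2-methylbut-3-yn-2-yloxy)-3-(2,4,5-trimethoxyphenyl)chromen-4-one F7. Semihydrogenation (H2, Pd/CaCO3 poisoned with Pb(OAc)2, quinoline, EtOAc) should give 7-methoxy-5-(2-methylbut-3-en-2-yloxy)-3-(2,4,5-trimethoxyphenyl)chromen-4-one F8. This tertiary allyl ether should rearrange at about 120 °C (PhNEt2) directly to 16, so that steps 6 to 8 are replaced and no metathesis is needed.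

## Further compounds

F1 | step 5 | (E)-1-(2-hydroxy-4,6-dimethoxyphenyl)-3-(2,4,5-trimethoxyphenyl)prop-2-en-1-one | COc1cc(O)c(C(=O)/C=C/c2cc(OC)c(OC)cc2OC)c(OC)c1
F2 | step 5 | 1-(2-hydroxy-4,6-dimethoxyphenyl)-3,3-dimethoxy-2-(2,4,5-trimethoxyphenyl)propan-1-one (racemic) | COC(OC)C(C(=O)c1c(O)cc(OC)cc1OC)c1cc(OC)c(OC)cc1OC
F3 | step 5 | 5,7-dimethoxy-3-(2,4,5-trimethoxyphenyl)chromen-4-one | COc1cc(OC)c2c(c1)occ(-c1cc(OC)c(OC)cc1OC)c2=O
F4 | step 3 | 1-(1-bromo-2,2-dimethoxyethyl)-2,4,5-trimethoxybenzene (racemic) | COC(OC)C(Br)c1cc(OC)c(OC)cc1OC
F5 | step 1 | 1-methoxy-3,5-bis(methoxymethoxy)benzene | COCOc1cc(OC)cc(OCOC)c1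
F6 | step 1 | 2-iodo-5-methoxy-1,3-bis(methoxymethoxy)benzene | COCOc1cc(OC)cc(OCOC)c1I
F7 | step 7 | 7-methoxy-5-(2-methylbut-3-yn-2-yloxy)-3-(2,4,5-trimethoxyphenyl)chromen-4-one | C#CC(C)(C)Oc1cc(OC)cc2occ(-c3cc(OC)c(OC)cc3OC)c(=O)c12
F8 | step 7 | 7-methoxy-5-(2-methylbut-3-en-2-yloxy)-3-(2,4,5-trimethoxyphenyl)chromen-4-one | C=CC(C)(C)Oc1cc(OC)cc2occ(-c3cc(OC)c(OC)cc3OC)c(=O)c12
A1 | alternative 1 | 4-methoxy-2-(methoxymethoxy)-6-[2-oxo-2-(2,4,5-trimethoxyphenyl)ethoxy]benzaldehyde | COCOc1cc(OC)cc(OCC(=O)c2cc(OC)c(OC)cc2OC)c1C=O
A2 | alternative 1 | racemic 3-hydroxy-7-methoxy-5-(methoxymethoxy)-3-(2,4,5-trimethoxyphenyl)chroman-4-one | COCOc1cc(OC)cc2c1C(=O)C(O)(c1cc(OC)c(OC)cc1OC)CO2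
A3 | alternative 2 | methyl 2-methyl-4-oxo-5-(2,4,5-trimethoxyphenyl)-4H-pyran-3-carboxylate | COC(=O)c1c(C)occ(-c2cc(OC)c(OC)cc2OC)c1=O
A4 | alternative 2 | methyl 5-methylhex-4-enoate | COC(=O)CCC=C(C)C
A5 | alternative 2 | 5,7-dihydroxy-6-(3-methylbut-2-enyl)-3-(2,4,5-trimethoxyphenyl)chromen-4-one | COc1cc(OC)c(-c2coc3cc(O)c(CC=C(C)C)c(O)c3c2=O)cc1OC
A6 | alternative 3 | (CO)5Cr=C(OMe)C(OMe)=CH2, pentacarbonyl[methoxy(1-methoxyethenyl)methylidene]chromium | COC(=C)C(OC)=[Cr](=C=O)(=C=O)(=C=O)(=C=O)=C=O
A7 | alternative 3 | 3-ethynyl-5,7-dimethoxychromen-4-one | COc1cc(OC)c2c(c1)occ(C#C)c2=O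
A8 | alternative 3 | 3-(2-hydroxy-4,5-dimethoxyphenyl)-5,7-dimethoxychromen-4-one | COc1cc(OC)c2c(c1)occ(-c1cc(OC)c(OC)cc1O)c2=O
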